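The ten-membered carbocycle is cut into a six-carbon unit (C1–C5 plus C10) and a four-carbon unit (C6–C9). Both junctions, C5–C6 and C9–C10, lie between oxygenated carbons (O5/O6 and O9/O10), the pattern left when two ring alkenes are oxidised. One irradiation joins (R)-2,4-dimethylcyclohex-2-enone to a 1-silyloxycyclobutene through exactly these two bonds. The resulting cyclohexanone-fused bicyclo[2.2.0]hexane then ring-expands under strain release to the cyclodeca-1,5-dienone. The cyclobutene partner is upgraded: its C7 acetate arm is already closed as the cis γ-lactone on O8, so no late C8 oxidation is needed, and it carries a C11 phosphonate for a mild final methylenation.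

Key step: step 11

Remark (numbering): ring carbons are C1 (ketone), C2, C3, C4 (CHMe), C5 (2-methylbutanoate), C6 (free OH), C7 and C8 (lactone CH and OCH), C9 (angelate), C10 (C(OH)Me); C11, C12, C13 are the lactone α-carbon, carbonyl and exocyclic CH2.
Remark (geometry): the cycloreversion is assumed to give the Z (ring-cis) C9=C10 enone, the more stable geometry of a conjugated double bond in a ten-membered ring; the C5=C6 geometry is immaterial.
Remark (C11): once C11 bears the phosphonate it is an acidic, freely epimerising centre of no consequence; it is left undefined in names and SMILES until step 19 removes it.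
Remark (racemates): compounds 8–10 are racemic and are drawn as the enantiomer that is carried on.
Remark (side chains): the (2R) configuration of the 2-methylbutanoate is taken from the target structure; (R)-2-methylbutanoic acid and angelic acid are purchased.

Step 1
Reactants: 1 (R)-pulegone
Product: 2 (3R)-3-methyl-6-(propan-2-ylidene)cyclohex-1-en-1-yl trifluoromethanesulfonate
Conditions: LiN(iPr)2, THF, −78 °C; PhNTf2, −78 → 0 °C; aq. NH4Cl
Reagents that add atoms: N-phenyl-bis(trifluoromethanesulfonimide), FC(F)(F)S(=O)(=O)N(c1ccccc1)S(=O)(=O)C(F)(F)F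
Why: Kinetic α'-deprotonation of the enone by the hindered amide and O-triflation of the cross-conjugated enolate (enol triflate formation) should give the dienyl triflate without touching the methyl-bearing stereocentre (later C4).

Step 2
Reactants: 2 dienyl triflate
Product: 3 (3R)-3-methyl-6-oxocyclohex-1-en-1-yl trifluoromethanesulfonate
Conditions: O3, CH2Cl2/MeOH, −78 °C; Me2S
Reagents that add atoms: ozone, [O-][O+]=O
Why: Chemoselective ozonolysis should cleave the electron-rich tetrasubstituted isopropylidene alkene and leave the electron-poor enol triflate double bond, unveiling the future C1 ketone.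

Step 3
Reactants: 3 triflyloxy enone
Product: 4 (R)-2,4-dimethylcyclohex-2-en-1-one
Conditions: MeZnCl, Pd(PPh3)4 (cat.), THF, 0 → 20 °C
Reagents that add atoms: methylzinc chloride, C[Zn]Cl
Why: Negishi cross-coupling (oxidative addition of zerovalent palladium into the activated alkenyl triflate, transmetalation from zinc, reductive elimination) installs the C10 methyl under neutral conditions that should not epimerise the γ-stereocentre.

Step 4
Reactants: 5 2,3-dihydrofuran; 6 trichloroacetyl chloride
Product: 8 (±)-cis-7,7-dichloro-2-oxabicyclo[3.2.0]heptan-6-one, via dichloroketene 7 (not isolated)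
Conditions: Zn dust (activated), Et2O/DME, 20 °C, ultrasound, slow addition of 6
Reagents that add atoms: none
Why: Ketene–enol ether [2+2] cycloaddition, with the ketene carbonyl carbon bonding to the enol ether β-carbon and suprafacial addition to the ring alkene, should give the cis-fused cyclobutanone that already holds C6, C7, C8–O and C9.

Step 5
Reactants: 8 dichlorocyclobutanone
Product: 9 (±)-cis-2-oxabicyclo[3.2.0]heptan-6-one
Conditions: Zn dust, AcOH, 20 °C
Reagents that add atoms: none
Why: Reductive dechlorination of the α,α-dichloroketone with zinc in acetic acid should remove both chlorines and leave the ring fusion untouched.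

Step 6
Reactants: 9 bicyclic ketone
Product: 10 (±)-endo-2-oxabicyclo[3.2.0]heptan-6-ol
Conditions: NaBH4, MeOH, −20 °C
Reagents that add atoms: none
Why: Borohydride reduction from the convex face of the cis-fused bicycle should give the endo alcohol as a single diastereomer, which provides the handle for resolution.

Step 7
Reactants: 10 racemic endo alcohol
Product: 11 (1R,5S,6S)-2-oxabicyclo[3.2.0]heptan-6-ol
Conditions: Amano lipase PS, vinyl acetate, MTBE, 30 °C, run to about 55% conversion; chromatography
Reagents that add atoms: none
Why: Lipase-catalysed kinetic resolution by transesterification should acylate the (6R) enantiomer (large ring-fusion carbon against small CH2) and leave the (1R,5S,6S) alcohol, which fixes the absolute configuration of C7 and C8.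

Step 8
Reactants: 11 resolved alcohol
Product: 12 (1R,5R)-2-oxabicyclo[3.2.0]heptane-3,6-dione
Conditions: RuCl3·xH2O (cat.), NaIO4, CCl4/MeCN/H2O, 20 °C
Reagents that add atoms: sodium periodate (oxygen source, via RuO4), [Na+].[O-]I(=O)(=O)=O
Why: RuO4 formed in the flask should oxidise the secondary alcohol to the ketone and the unhindered O–CH2 group to the lactone carbonyl C12 (ether-to-lactone oxidation), the tertiary O–CH on the strained ring being the slower site.

Step 9
Reactants: 12 keto lactone
Product: 13 (1R,5R)-6-[(tert-butyldimethylsilyl)oxy]-2-oxabicyclo[3.2.0]hept-6-en-3-one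
Conditions: TBSOTf, then Et3N, CH2Cl2, −78 → 0 °C
Reagents that add atoms: tert-butyldimethylsilyl trifluoromethanesulfonate, CC(C)(C)[Si](C)(C)OS(=O)(=O)C(F)(F)F
Why: Soft enolisation and O-silylation can only place the double bond at C6=C9, because an enol double bond to the ring-fusion carbon C7 would be shared by the four- and five-membered rings, so regiochemistry is fixed and C7 cannot epimerise.

Step 10
Reactants: 13 silyloxycyclobutene lactone
Product: 15 diethyl [(1R,5R)-6-[(tert-butyldimethylsilyl)oxy]-3-oxo-2-oxabicyclo[3.2.0]hept-6-en-4-yl]phosphonate, via lactone enol phosphate 14 (not isolated)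
Conditions: LiN(iPr)2 (1.1 equiv), THF, −78 °C; ClP(O)(OEt)2; LiN(iPr)2 (2.2 equiv), −78 → 0 °C; AcOH
Reagents that add atoms: diethyl chlorophosphate, CCOP(Cl)(=O)OCC
Why: O-phosphorylation of the lactone enolate and base-induced 1,3-migration of phosphorus from oxygen to carbon (vinyl phosphate to phosphonate rearrangement) should place the phosphonate on C11, the ketone being masked as the silyl enol ether so that the lactone is the only enolisable carbonyl.

Step 11
Reactants: 4 (R)-2,4-dimethylcyclohex-2-en-1-one; 15 phosphonate-bearing silyloxycyclobutene lactone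
Product: 16 cis-anti-cis tetracyclic photoadduct
Conditions: hν (350 nm, Pyrex), CH2Cl2, −20 °C, 4 (1.5 equiv) added in portions
Reagents that add atoms: none
Why: Light of 350 nm excites only enone 4, whose triplet forms an exciplex and then a triplet 1,4-biradical with the electron-rich enol ether double bond of 15, and spin inversion followed by radical–radical collapse completes the cyclobutane C5–C6–C9–C10. The closest known reaction type is the enone [2+2] photocycloaddition with silyl enol ethers and with cyclobutenes. The four-membered ring therefore closes stepwise, one σ-bond after the other, by biradical combination and not in a concerted way. C5 and C10 are set by addition anti to the C4 methyl with a cis six/four fusion, and C6 and C9 by the cis geometry of the cyclobutene and attack on its convex face, anti to the lactone. The one selectivity the step needs is the head-to-tail orientation (C6 to the β-carbon C5, C9 to the α-carbon C10), which the silyloxy donor on C6 imposes as in enone–enol ether additions. Facial and fusion isomers need not be separated, because C5, C6, C9 and C10 all become trigonal in step 12 while C4, C7 and C8 come unchanged from 4 and 15.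

Step 12
Reactants: 16 photoadduct
Product: 17 ten-membered (9Z)-dienone lactone with C5=C6 silyl enol ether
Conditions: degassed o-xylene, 2,6-di-tert-butylpyridine (cat.), sealed tube, 190 °C
Reagents that add atoms: none
Why: Thermal cycloreversion of the bicyclo[2.2.0]hexane (the shared C6–C9 bond breaks first and the 1,4-diyl fragments across C5–C10, the weakest remaining bond, next to the ketone) should merge the six- and four-membered rings into the cyclodeca-1,5-dienone, while the lactone bridging C7–C8 disfavours the alternative C7–C8 cleavage and the Cope isomer.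

Step 13
Reactants: 17 dienone silyl enol ether
Product: 18 (5S)-5-bromo-6-ketone
Conditions: NBS, NaHCO3, THF, −78 → −40 °C
Reagents that add atoms: N-bromosuccinimide, BrN1C(=O)CCC1=O
Why: Electrophilic α-bromination of the silyl enol ether should deliver bromine to the peripheral face of the medium ring, anti to the C3–C4 bond with H4 eclipsing the enol ether, that is trans to the C4 methyl, whichever geometry the enol ether has.

Step 14
Reactants: 18 bromo ketone; 19 (R)-2-methylbutanoic acid
Product: 21 (5R)-5-[(2R)-2-methylbutanoyloxy]-6-ketone, via caesium (R)-2-methylbutanoate 20 (not isolated)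
Conditions: 19, Cs2CO3, DMF, 0 °C; then 18, 0 → 20 °C
Reagents that add atoms: none
Why: SN2 displacement of the carbonyl-activated secondary bromide by the weakly basic carboxylate proceeds with inversion, which sets C5 with O5 cis to the C4 methyl and installs the ester in the same operation.

Step 15
Reactants: 21 α-acyloxy ketone
Product: 22 (6R)-6-alcohol
Conditions: NaBH4, MeOH/CH2Cl2 (1:1), −78 °C
Reagents that add atoms: none
Why: Borohydride reduction at low temperature should take the activated α-acyloxy ketone in preference to the conjugated enone, with hydride adding anti to the C5–O bond (polar 1,2-induction) and anti to the lactone CH2 on C7, which places the C6 hydroxyl trans to O5 and cis to C11.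

Step 16
Reactants: 22 C6 alcohol
Product: 23 6-O-triethylsilyl ether
Conditions: TESOTf, 2,6-lutidine, CH2Cl2, −78 °C
Reagents that add atoms: triethylsilyl trifluoromethanesulfonate, CC[Si](CC)(CC)OS(=O)(=O)C(F)(F)F
Why: Silylation with the silyl triflate and a hindered pyridine base protects the only free hydroxyl at once, before acyl migration from O5 or lactone migration to O6 can set in.

Step 17
Reactants: 23 (9Z)-enone
Product: 24 (9R,10R)-9,10-diol
Conditions: OsO4 (cat.), NMO, citric acid, tBuOH/H2O, 20 °C
Reagents that add atoms: osmium tetroxide, O=[Os](=O)(=O)=O; N-methylmorpholine N-oxide, C[N+]1([O-])CCOCC1; water, O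
Why: Catalytic syn-dihydroxylation (Upjohn conditions, with citric acid for the electron-poor alkene) should take place on the exposed face of the Z-enone, anti to the C6–C7 ring segment, which places O9 trans to O8 and, by syn addition to the Z double bond, O10 cis to O9.

Step 18
Reactants: 24 diol; 25 angelic acid
Product: 27 9-O-angelate, via angelic 2,4,6-trichlorobenzoic anhydride 26 (not isolated)
Conditions: 25, 2,4,6-trichlorobenzoyl chloride, Et3N, toluene, 20 °C; then 24, 80 °C
Reagents that add atoms: none
Why: Yamaguchi esterification through the pre-formed mixed anhydride acylates the only free secondary hydroxyl (C10–OH is tertiary) and is the protocol that keeps the Z geometry of the angelate.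

Step 19
Reactants: 27 phosphono lactone
Product: 28 α-methylene lactone (6-O-triethylsilyl target)
Conditions: aq. HCHO (37%), K2CO3, THF, 0 °C
Reagents that add atoms: formaldehyde, C=O
Why: Horner–Wadsworth–Emmons olefination of the acidic α-phosphono lactone with formaldehyde needs only carbonate, so the C1 ketone, both esters and the epimerisable 2-methylbutanoate centre are not enolised, and the undefined C11 centre disappears.

Step 20
Reactants: 28 silyl ether
Product: 29 target CNP0226386.1
Conditions: HF·pyridine, pyridine/THF, 0 °C
Reagents that add atoms: none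
Why: Buffered fluoride desilylation frees the C6 hydroxyl under conditions that tolerate the α-methylene lactone, the angelate and the tertiary α-hydroxy ketone and that do not promote acyl migration.

Compound list
1 | (R)-pulegone, (5R)-5-methyl-2-(propan-2-ylidene)cyclohexan-1-one | C[C@@H]1CCC(=C(C)C)C(=O)C1 | starting material
2 | (3R)-3-methyl-6-(propan-2-ylidene)cyclohex-1-en-1-yl trifluoromethanesulfonate | C[C@@H]1CCC(=C(C)C)C(OS(=O)(=O)C(F)(F)F)=C1 | intermediate
3 | (3R)-3-methyl-6-oxocyclohex-1-en-1-yl trifluoromethanesulfonate | C[C@@H]1CCC(=O)C(OS(=O)(=O)C(F)(F)F)=C1 | intermediate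
4 | (R)-2,4-dimethylcyclohex-2-en-1-one | CC1=C[C@H](C)CCC1=O | intermediate
5 | 2,3-dihydrofuran | C1CC=CO1 | starting material
6 | trichloroacetyl chloride | ClC(=O)C(Cl)(Cl)Cl | starting material
7 | dichloroketene (not isolated) | ClC(Cl)=C=O | intermediate
8 | (±)-cis-7,7-dichloro-2-oxabicyclo[3.2.0]heptan-6-one, racemate, (1S,5R) enantiomer drawn | C1O[C@H]2[C@@H](C1)C(=O)C2(Cl)Cl | intermediate
9 | (±)-cis-2-oxabicyclo[3.2.0]heptan-6-one, racemate, (1R,5R) enantiomer drawn | C1O[C@H]2[C@@H](C1)C(=O)C2 | intermediate
10 | (±)-endo-2-oxabicyclo[3.2.0]heptan-6-ol, racemate, (1R,5S,6S) enantiomer drawn | C1O[C@H]2[C@@H](C1)[C@@H](O)C2 | intermediate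
11 | (1R,5S,6S)-2-oxabicyclo[3.2.0]heptan-6-ol, single enantiomer | C1O[C@H]2[C@@H](C1)[C@@H](O)C2 | intermediate
12 | (1R,5R)-2-oxabicyclo[3.2.0]heptane-3,6-dione (cis γ-lactone on a cyclobutanone; C7 and C8 of the target) | O=C1O[C@H]2[C@@H](C1)C(=O)C2 | intermediate
13 | (1R,5R)-6-[(tert-butyldimethylsilyl)oxy]-2-oxabicyclo[3.2.0]hept-6-en-3-one | O=C1O[C@H]2[C@@H](C1)C(O[Si](C)(C)C(C)(C)C)=C2 | intermediate
14 | diethyl enol phosphate of lactone 13 (ketene acetal phosphate, not isolated) | CCOP(=O)(OCC)OC1=C[C@H]2C(O[Si](C)(C)C(C)(C)C)=C[C@H]2O1 | intermediate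
15 | diethyl [(1R,5R)-6-[(tert-butyldimethylsilyl)oxy]-3-oxo-2-oxabicyclo[3.2.0]hept-6-en-4-yl]phosphonate, the 1-silyloxycyclobutene with the C7 acetate unit closed on O8, epimers at the phosphonate carbon | O=C1O[C@H]2[C@@H](C1P(=O)(OCC)OCC)C(O[Si](C)(C)C(C)(C)C)=C2 | intermediate
16 | cis-anti-cis photoadduct: cyclohexanone (C1–C5, C10; 4-Me, 10-Me) cis-fused at C5–C10 to cyclobutane C5–C6–C9–C10, which is fused at C6–C9, anti, to cyclobutane C6–C7–C8–C9 carrying 6-OTBS and the cis γ-lactone C7–C11–C12(=O)–O8 with the C11 phosphonate | O=C1CC[C@@H](C)[C@H]2[C@]1(C)[C@@H]3[C@H]4OC(=O)C(P(=O)(OCC)OCC)[C@H]4[C@]23O[Si](C)(C)C(C)(C)C | intermediate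
17 | ten-membered dienone: C1 ketone, (9Z)-C9=C10 enone with 10-Me, C5=C6 TBS enol ether (C4 and C7 trans), (4R)-Me, cis γ-lactone across C7–C8, C11 phosphonate | C/C1=C/[C@H]2OC(=O)C(P(=O)(OCC)OCC)[C@H]2/C(O[Si](C)(C)C(C)(C)C)=C/[C@H](C)CCC1=O | intermediate
18 | (5S)-5-bromo-6-ketone of 17 (Br trans to the C4 methyl) | C/C1=C/[C@H]2OC(=O)C(P(=O)(OCC)OCC)[C@H]2C(=O)[C@@H](Br)[C@H](C)CCC1=O | intermediate
19 | (R)-2-methylbutanoic acid | CC[C@@H](C)C(=O)O | starting material
20 | caesium (R)-2-methylbutanoate (not isolated) | CC[C@@H](C)C(=O)[O-].[Cs+] | intermediate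
21 | (5R)-5-[(2R)-2-methylbutanoyloxy]-6-ketone (O5 cis to the C4 methyl) | C/C1=C/[C@H]2OC(=O)C(P(=O)(OCC)OCC)[C@H]2C(=O)[C@H](OC(=O)[C@H](C)CC)[C@H](C)CCC1=O | intermediate
22 | (6R)-6-hydroxy-5-ester (6-OH trans to O5, cis to C11) | C/C1=C/[C@H]2OC(=O)C(P(=O)(OCC)OCC)[C@H]2[C@@H](O)[C@H](OC(=O)[C@H](C)CC)[C@H](C)CCC1=O | intermediate
23 | 6-O-triethylsilyl ether of 22 | C/C1=C/[C@H]2OC(=O)C(P(=O)(OCC)OCC)[C@H]2[C@@H](O[Si](CC)(CC)CC)[C@H](OC(=O)[C@H](C)CC)[C@H](C)CCC1=O | intermediate
24 | (9R,10R)-9,10-diol of 23 (O9 trans to O8, O10 cis to O9) | C[C@@]1(O)[C@H](O)[C@H]2OC(=O)C(P(=O)(OCC)OCC)[C@H]2[C@@H](O[Si](CC)(CC)CC)[C@H](OC(=O)[C@H](C)CC)[C@H](C)CCC1=O | intermediate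
25 | angelic acid, (Z)-2-methylbut-2-enoic acid | C/C=C(/C)C(=O)O | starting material
26 | angelic 2,4,6-trichlorobenzoic anhydride (not isolated) | C/C=C(/C)C(=O)OC(=O)c1c(Cl)cc(Cl)cc1Cl | intermediate
27 | 9-O-angelate of 24 | C[C@@]1(O)[C@H](OC(=O)/C(C)=C\C)[C@H]2OC(=O)C(P(=O)(OCC)OCC)[C@H]2[C@@H](O[Si](CC)(CC)CC)[C@H](OC(=O)[C@H](C)CC)[C@H](C)CCC1=O | intermediate
28 | 6-O-triethylsilyl ether of the target (α-methylene lactone in place) | C[C@@]1(O)[C@H](OC(=O)/C(C)=C\C)[C@H]2OC(=O)C(=C)[C@H]2[C@@H](O[Si](CC)(CC)CC)[C@H](OC(=O)[C@H](C)CC)[C@H](C)CCC1=O | intermediate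
29 | CNP0226386.1 | C=C1C(=O)O[C@H]2[C@@H]1[C@@H](O)[C@H](OC(=O)[C@H](C)CC)[C@H](C)CCC(=O)[C@](C)(O)[C@@H]2OC(=O)/C(C)=C\C | target

Total step count: 20. Longest linear sequence: 17 steps (steps 4–20, from 2,3-dihydrofuran); the enone branch (steps 1–3) joins at step 11.

Steps most likely to fail

Step 11. The excited enone may be lost to dimerisation or add in the head-to-head sense. Enol ether 15, whose C8 oxygen is an allylic carboxylate, may also lose that oxygen by β-elimination to a cyclobutenone, either while it is made (steps 9–10) or under irradiation. The fallback changes the partner to the ether oxidation level and raises C12 afterwards. It sets out from 11: oxidation of the alcohol alone with Dess–Martin periodinane should give (1R,5R)-2-oxabicyclo[3.2.0]heptan-6-one F1, and kinetic enolisation (LiN(iPr)2, TBSCl, THF/DMPU, −78 °C) its tert-butyldimethylsilyl enol ether F2, a plain cyclic-ether donor without a leaving group. Irradiation with 4 should give the ether photoadduct F3, and RuCl3/NaIO4 then oxidises the O–CH2 group to the lactone photoadduct F4. The C1 ketone is masked as its trimethylsilyl enol ether F5 (LiN(iPr)2, TMSCl), the lactone is phosphorylated to the enol phosphate F6 and rearranged as in step 10, and dilute acid on work-up frees the ketone, which brings the route back at 16.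

Step 12. At the temperature of cycloreversion the product may react on: Cope rearrangement to the 1,2-divinylcyclohexane isomer, transannular addition of the new silyl enol ether to the conjugated enone, or formation of the E enone. The fallback fragments at the carbinol oxidation level, where the product has no acceptor. It sets out from 16: NaBH4 reduction of the C1 ketone should give the C1 carbinol F7 (either epimer), thermolysis under the conditions of step 12 the ten-membered dienol F8, and MnO2 oxidation of the allylic alcohol returns the route at 17.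

Step 14. Substitution at the hindered C5 may be outrun by E2 loss of HBr towards C4, or the configuration may erode through bromide exchange and enolisation of the bromo ketone. The fallback puts oxygen on first and inverts it afterwards. It sets out from 17: Rubottom oxidation (mCPBA, NaHCO3, CH2Cl2, −20 °C; then Et3N·3HF) should deliver oxygen to the same peripheral face as bromine and give the (5S)-α-hydroxy ketone F9. Mitsunobu esterification with 19 (PPh3, DIAD, THF, 0 °C) then inverts C5 and returns the route at 21.

Further compounds
F1 | step 11 | (1R,5R)-2-oxabicyclo[3.2.0]heptan-6-one | C1O[C@H]2[C@@H](C1)C(=O)C2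
F2 | step 11 | (1R,5R)-6-[(tert-butyldimethylsilyl)oxy]-2-oxabicyclo[3.2.0]hept-6-ene | C1O[C@H]2[C@@H](C1)C(O[Si](C)(C)C(C)(C)C)=C2
F3 | step 11 | ether photoadduct (as 16 with O8–CH2–CH2 in place of the phosphono lactone) | O=C1CC[C@@H](C)[C@H]2[C@]1(C)[C@@H]3[C@H]4OCC[C@H]4[C@]23O[Si](C)(C)C(C)(C)C
F4 | step 11 | lactone photoadduct (16 without the phosphonate) | O=C1CC[C@@H](C)[C@H]2[C@]1(C)[C@@H]3[C@H]4OC(=O)C[C@H]4[C@]23O[Si](C)(C)C(C)(C)C
F5 | step 11 | C1 trimethylsilyl enol ether of F4 | C[Si](C)(C)OC1=CC[C@@H](C)[C@H]2[C@]1(C)[C@@H]3[C@H]4OC(=O)C[C@H]4[C@]23O[Si](C)(C)C(C)(C)C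
F6 | step 11 | lactone enol phosphate of F5 | C[Si](C)(C)OC1=CC[C@@H](C)[C@H]2[C@]1(C)[C@@H]3[C@H]4OC(OP(=O)(OCC)OCC)=C[C@H]4[C@]23O[Si](C)(C)C(C)(C)C
F7 | step 12 | C1 carbinol of 16 (C1 epimers) | OC1CC[C@@H](C)[C@H]2[C@]1(C)[C@@H]3[C@H]4OC(=O)C(P(=O)(OCC)OCC)[C@H]4[C@]23O[Si](C)(C)C(C)(C)C
F8 | step 12 | ten-membered dienol (17 with C1 carbinol) | C/C1=C/[C@H]2OC(=O)C(P(=O)(OCC)OCC)[C@H]2/C(O[Si](C)(C)C(C)(C)C)=C/[C@H](C)CCC1O
F9 | step 14 | (5S)-5-hydroxy-6-ketone | C/C1=C/[C@H]2OC(=O)C(P(=O)(OCC)OCC)[C@H]2C(=O)[C@@H](O)[C@H](C)CCC1=O
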